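Which of the four flasks ends with the most product, and how much does each hold?

common to all: substrate 0.27 M; partner 0.216 M; free catalyst 46 mM; time 3.0 h

| flask | temperature | remark |
|---|---|---|
| Sunday's | 25 °C |  |
| Monday's | 50 °C |  |
| Tuesday's |  | at 50 °C until 50 min, from then on at 0 °C |
| Wednesday's | 0 °C |  |

- the best flask by amount of product, in percent of the substrate charged; "all alike" if 1.5 percentage points covers them all (Sunday's / Monday's / Tuesday's / Wednesday's / all alike)
- amount of product at the end, in percent of the substrate charged, Sunday's
- amount of product at the end, in percent of the substrate charged, Monday's
- amount of product at the end, in percent of the substrate charged, Tuesday's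
- amount of product at the end, in percent of the substrate charged, Wednesday's

- the list of constants is for 50 °C, to be carried to other temperatures by the activation energies and enthalpies

    substrate + free catalyst → catalyst intermediate A (k1 = 0.26 L mol⁻¹ s⁻¹, Ea1 = 49.0 kJ mol⁻¹)
    partner + catalyst intermediate A → catalyst intermediate B (k2 = 0.014 L mol⁻¹ s⁻¹, Ea2 = 75.0 kJ mol⁻¹)
    catalyst intermediate B ⇌ by-product + catalyst intermediate C (K3 = 0.092 M, k3 = 0.058 s⁻¹, Ea3 = 76.0 kJ mol⁻¹, ΔH3 = −55.0 kJ mol⁻¹)
    catalyst intermediate C ⇌ free catalyst + product (K4 = 0.12 M, k4 = 0.0013 s⁻¹, Ea4 = 93.0 kJ mol⁻¹, ΔH4 = −3.00 kJ mol⁻¹)
    partner ⇌ dormant form (K5 = 2.3, k5 = 3.4 × 10⁻⁵ s⁻¹, Ea5 = 111 kJ mol⁻¹, ΔH5 = −44.0 kJ mol⁻¹)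
    (constants at 50 °C)

Each product released has cost one partner, taken up by catalyst intermediate A, so it pays to count the fraction of partner left and not the product made. Monday's flask holds less partner than substrate, which makes the partner the limiting reagent. Its partner allowance, partner charged over substrate charged, is 80.0%, and that is the ceiling on the product. A neighbour, Monday's flask with 0.13 M of partner, looks nearly the same, yet its allowance is 48.1%.

Whether a flask reaches its allowance in time can be reckoned from the catalyst's two waits per turn. Release of product from catalyst intermediate C costs a fixed wait, and uptake of partner costs a wait that grows as [partner] thins. Summed over Monday's charge, the fixed waits take 1.00 h. The rest of the 3.0 h acts as a pseudo-first-order decay of the partner with time constant 25.9 min, which leaves 0.976% of it. The partner also slips into the dormant form, at 5.28% of its uptake rate when the whole catalyst charge stands as intermediate A. With the push back of by-product left aside, this reckoning gives 75.0% for Monday's.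

The neighbour's fixed waits are shorter, 0.604 h, so 0.387% of its partner is left and it should reach 45.4%. The two differ in the size of the allowance, and in this reckoning the fixed waits of each are shorter than the 3.0 h, though that comparison leaves aside the push back of by-product.

Tuesday's flask is hot for 50 min, shorter than Monday's fixed waits. Even with the whole catalyst charge standing as intermediate C, its release then comes to 66.4% of the substrate, which is less than Monday's figure. Wednesday's release is 560 times slower, and the same ceiling falls to 0.424%. Sunday's ceiling was not reckoned here.

The forecast names Monday's as best, with 6.7% for Sunday's, 61% for Monday's, 27% for Tuesday's and 0.02% for Wednesday's, from “quasi-steady hand stepping of the catalyst cycle”. For Monday's it stands lower than the reckoning above.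

The simulation gives 6.77% for Sunday's, 62.3% for Monday's, 26.2% for Tuesday's and 0.0208% for Wednesday's, so Monday's is best. Monday's product stands 13 percentage points under the reckoning and below its allowance of 80.0%, with 4.12% of the partner left against 0.976% reckoned, and at 30.0 h that flask holds 77.6%. On the neighbour, the same count gave an allowance of 48.1%, 0.387% of partner left and 45.4% of product. That flask ends with 0.85% of its partner left, 40% of its substrate unbound, and 42.8% of product.

(Its constants are made up; no experiment stands behind them.)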